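The cyclohexenol ring (C1 carbinol, C2=C3, C4 carrying the chain, C5, C6) is assembled while C3 is a ketone carbon and the chain carbons C1′ (CHCH3), C2′ and C3′ (CHOAc) are tied back to C2 as a temporary second six-membered ring. A Michael/aldol [3+3] annulation of this cyclohexanone with methyl vinyl ketone forms C4–C5 and C1–C2 in one operation; it exploits C2 and C4 as the two α-carbons of C3, and the rigid bicyclo[3.3.1]nonanone relays the bought C1′ stereocentre to C4 and C1. A Grob fragmentation pushed by the C3′ oxygen then cuts C2–C3′, unveiling the C2=C3 alkene and a C3′ aldehyde for the enoate.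

Key step: step 3

Remark: 1 is taken as a catalogue compound (it is otherwise three known steps from (R)-pulegone); locants in the Why lines follow the name of the compound discussed.

Step 1
Reactants: 1 (R)-5-methylcyclohex-2-en-1-one
Product: 3 (3R,5R)-3-hydroxy-5-methylcyclohexan-1-one, via β-boryl ketone 2 (not isolated)
Conditions: B2pin2, CuCl (3 mol %), NaOt-Bu, Xantphos, MeOH, THF, rt; then NaBO3·4H2O, THF/H2O, rt
Reagents that add atoms: bis(pinacolato)diboron, CC1(C)OB(OC1(C)C)B1OC(C)(C)C(C)(C)O1 (boron of 2, lost again); sodium perborate, [Na+].[Na+].O[B-]1(O)OO[B-](O)(O)OO1 (hydroxyl oxygen)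
Why: Copper-catalysed conjugate borylation should add boron to C3 on the face opposite to the C5 methyl group, and perborate oxidation replaces boron by hydroxyl with retention, giving the trans-3,5 pattern.

Step 2
Reactants: 3 (3R,5R)-3-hydroxy-5-methylcyclohexan-1-one
Product: 4 (3R,5R)-3-[(tert-butyldimethylsilyl)oxy]-5-methylcyclohexan-1-one
Conditions: TBSCl, imidazole, DMF, rt
Reagents that add atoms: tert-butyldimethylsilyl chloride, CC(C)(C)[Si](C)(C)Cl
Why: Standard silylation of the secondary alcohol; the silyl ether later serves as the fluoride-operated switch for the fragmentation.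

Step 3
Reactants: 4 (3R,5R)-3-[(tert-butyldimethylsilyl)oxy]-5-methylcyclohexan-1-one; 5 methyl vinyl ketone (but-3-en-2-one)
Product: 8 (1S,2R,5S,6R,8R)-8-[(tert-butyldimethylsilyl)oxy]-2-hydroxy-2,6-dimethylbicyclo[3.3.1]nonan-9-one, via lithium enolate 6 (not isolated), via Michael-adduct enolate 7 (not isolated)
Conditions: LiN(i-Pr)2, THF, −78 °C; 5, −78 → −30 °C; AcOH, −78 °C
Reagents that add atoms: none
Why: LiN(i-Pr)2 removes the α-proton distal to the silyloxy carbon to give 6, which adds in conjugate fashion to 5; the side-chain enolate so formed takes the α′-proton by a 1,5-shift to give 7, and 7 adds to the side-chain ketone, so the C5–C4 bond and the C1–C2 bond of 8 form in one flask. This is the tandem Michael/intramolecular aldol (α,α′-annulation) that turns cyclohexanones and vinyl ketones into bridged bicyclo[3.3.1]nonan-9-one ketols; the first bond is intermolecular and the new six-membered ring closes by a 6-(enolendo)-exo-trig aldol. Bridgehead C5 is set by attack of 5 on the enolate face opposite to the adjacent methyl group, trans to the bought stereocentre, and C1 then follows because the one-carbon bridge can only span cis. The carbinol centre C2 is set in the lithium-chelated chair transition state, which places the alkoxide syn to the C9 carbonyl and the methyl group equatorial. The step needs enolisation away from the silyloxy carbon (kinetic deprotonation of β-silyloxy ketones goes to the far side), bridged and not fused aldol closure (under aprotic, cold conditions the side-chain methyl is not enolised, while the α′-proton is reached intramolecularly) and no β-elimination of silanolate (in the reacting enolate the C–OSi bond lies pseudo-equatorial, out of the π-plane).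

Step 4
Reactants: 8 (1S,2R,5S,6R,8R)-8-[(tert-butyldimethylsilyl)oxy]-2-hydroxy-2,6-dimethylbicyclo[3.3.1]nonan-9-one
Product: 9 (1S,2R,5S,6R,8R,9S)-8-[(tert-butyldimethylsilyl)oxy]-2,6-dimethylbicyclo[3.3.1]nonane-2,9-diol
Conditions: SmI2, MeOH, THF, 0 °C
Reagents that add atoms: none
Why: In this chelation-controlled electron-transfer reduction of a β-hydroxy ketone, trivalent samarium bridges the tertiary hydroxyl and the ketyl oxygen, so both oxygens should end on the same face and the C9 hydroxyl becomes antiperiplanar to the C1–C8 bond.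

Step 5
Reactants: 9 (1S,2R,5S,6R,8R,9S)-8-[(tert-butyldimethylsilyl)oxy]-2,6-dimethylbicyclo[3.3.1]nonane-2,9-diol
Product: 10 (1R,2R,5S,6R,8R,9S)-8-[(tert-butyldimethylsilyl)oxy]-2-hydroxy-2,6-dimethylbicyclo[3.3.1]nonan-9-yl methanesulfonate
Conditions: MsCl, Et3N, CH2Cl2, −20 → 0 °C
Reagents that add atoms: methanesulfonyl chloride, CS(=O)(=O)Cl
Why: Sulfonylation through sulfene should take the secondary bridge alcohol only, the tertiary alcohol and the silyl ether being unreactive (selective mesylation).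

Step 6
Reactants: 10 (1R,2R,5S,6R,8R,9S)-8-[(tert-butyldimethylsilyl)oxy]-2-hydroxy-2,6-dimethylbicyclo[3.3.1]nonan-9-yl methanesulfonate
Product: 12 (3R)-3-[(1S,4R)-4-hydroxy-4-methylcyclohex-2-en-1-yl]butanal, via ammonium alkoxide 11 (not isolated)
Conditions: Bu4NF, THF, 0 °C → rt
Reagents that add atoms: none
Why: Fluoride frees the C8 alkoxide, whose lone pair, the C1–C8 bond and the C9–OMs bond are antiperiplanar, so a Grob fragmentation should open the temporary ring to the cis-cyclohexene and the aldehyde without touching a stereocentre.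

Step 7
Reactants: 12 (3R)-3-[(1S,4R)-4-hydroxy-4-methylcyclohex-2-en-1-yl]butanal; 13 methyl propiolate
Product: 15 methyl (4S,6R)-4-hydroxy-6-[(1S,4R)-4-hydroxy-4-methylcyclohex-2-en-1-yl]hept-2-ynoate, via alkynylzinc 14 (not isolated)
Conditions: Me2Zn (excess), (R,R)-ProPhenol (20 mol %), Ph3PO, toluene, 0 °C
Reagents that add atoms: none
Why: Catalytic asymmetric addition of the zinc acetylide of 13 to the aldehyde sets the (S)-carbinol under reagent control, the ligand enantiomer being the one that directs Re-face attack (the antipode is used if the sense on this aldehyde is the reverse).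

Step 8
Reactants: 15 methyl (4S,6R)-4-hydroxy-6-[(1S,4R)-4-hydroxy-4-methylcyclohex-2-en-1-yl]hept-2-ynoate
Product: 17 methyl (2Z,4S,6R)-4-hydroxy-6-[(1S,4R)-4-hydroxy-4-methylcyclohex-2-en-1-yl]-2-iodohept-2-enoate, via alkenylalanate 16 (not isolated)
Conditions: NaAlH2(OCH2CH2OCH3)2, THF, −72 °C; then I2, −72 → −10 °C
Reagents that add atoms: iodine, II
Why: The alkoxide-bound aluminium hydride delivers hydride to C3 and leaves aluminium on C2 cis to the carbinol (trans-hydroalumination of a γ-hydroxy ynoate), and iodine replaces aluminium with retention, which fixes the alkene geometry with the ester trans to C4.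

Step 9
Reactants: 17 methyl (2Z,4S,6R)-4-hydroxy-6-[(1S,4R)-4-hydroxy-4-methylcyclohex-2-en-1-yl]-2-iodohept-2-enoate; 18 5-bromo-2-methylpent-2-ene
Product: 20 methyl (2E,4S,6R)-4-hydroxy-6-[(1S,4R)-4-hydroxy-4-methylcyclohex-2-en-1-yl]-2-(4-methylpent-3-en-1-yl)hept-2-enoate, via alkylzinc bromide 19 (not isolated)
Conditions: 18, Zn, LiCl, THF, 40 °C; then 17, Pd(dppf)Cl2 (5 mol %), THF, 45 °C
Reagents that add atoms: none
Why: Negishi coupling of the alkenyl iodide with the primary alkylzinc reagent proceeds with retention of alkene geometry, and alkylzinc halides tolerate the two free hydroxyls when used in excess.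

Step 10
Reactants: 20 methyl (2E,4S,6R)-4-hydroxy-6-[(1S,4R)-4-hydroxy-4-methylcyclohex-2-en-1-yl]-2-(4-methylpent-3-en-1-yl)hept-2-enoate
Product: 21 methyl (2E,4S,6R)-4-acetoxy-6-[(1S,4R)-4-hydroxy-4-methylcyclohex-2-en-1-yl]-2-(4-methylpent-3-en-1-yl)hept-2-enoate
Conditions: Ac2O, pyridine, DMAP (cat.), CH2Cl2, 0 °C
Reagents that add atoms: acetic anhydride, CC(=O)OC(C)=O
Why: DMAP-catalysed acetylation should take the secondary allylic alcohol much faster than the hindered tertiary one.

Compound list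
1 | (R)-5-methylcyclohex-2-en-1-one | C[C@H]1CC(=O)C=CC1 | starting material
2 | (3R,5R)-3-methyl-5-(4,4,5,5-tetramethyl-1,3,2-dioxaborolan-2-yl)cyclohexan-1-one | C[C@H]1CC(=O)C[C@H](B2OC(C)(C)C(C)(C)O2)C1 | intermediate
3 | (3R,5R)-3-hydroxy-5-methylcyclohexan-1-one (OH trans to CH3) | C[C@H]1CC(=O)C[C@H](O)C1 | intermediate
4 | (3R,5R)-3-[(tert-butyldimethylsilyl)oxy]-5-methylcyclohexan-1-one | C[C@H]1CC(=O)C[C@H](O[Si](C)(C)C(C)(C)C)C1 | intermediate
5 | methyl vinyl ketone (but-3-en-2-one) | CC(=O)C=C | starting material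
6 | lithium (3R,5R)-5-[(tert-butyldimethylsilyl)oxy]-3-methylcyclohex-1-en-1-olate | C[C@H]1C=C(O[Li])C[C@H](O[Si](C)(C)C(C)(C)C)C1 | intermediate
7 | lithium (3R,5R,6S)-3-[(tert-butyldimethylsilyl)oxy]-5-methyl-6-(3-oxobutyl)cyclohex-1-en-1-olate | CC(=O)CC[C@H]1[C@H](C)C[C@@H](O[Si](C)(C)C(C)(C)C)C=C1O[Li] | intermediate
8 | (1S,2R,5S,6R,8R)-8-[(tert-butyldimethylsilyl)oxy]-2-hydroxy-2,6-dimethylbicyclo[3.3.1]nonan-9-one (2-OH axial, syn to C9=O; 6-CH3 trans to the C5–C4 bond) | O=C1[C@@H]2[C@](C)(O)CC[C@H]1[C@H](C)C[C@H]2O[Si](C)(C)C(C)(C)C | intermediate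
9 | (1S,2R,5S,6R,8R,9S)-8-[(tert-butyldimethylsilyl)oxy]-2,6-dimethylbicyclo[3.3.1]nonane-2,9-diol (9-OH syn to 2-OH) | O[C@@H]1[C@@H]2[C@](C)(O)CC[C@H]1[C@H](C)C[C@H]2O[Si](C)(C)C(C)(C)C | intermediate
10 | (1R,2R,5S,6R,8R,9S)-8-[(tert-butyldimethylsilyl)oxy]-2-hydroxy-2,6-dimethylbicyclo[3.3.1]nonan-9-yl methanesulfonate | CS(=O)(=O)O[C@@H]1[C@@H]2[C@](C)(O)CC[C@H]1[C@H](C)C[C@H]2O[Si](C)(C)C(C)(C)C | intermediate
11 | tetrabutylammonium C8-alkoxide of desilylated 10 | CS(=O)(=O)O[C@@H]1[C@@H]2[C@](C)(O)CC[C@H]1[C@H](C)C[C@H]2[O-].CCCC[N+](CCCC)(CCCC)CCCC | intermediate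
12 | (3R)-3-[(1S,4R)-4-hydroxy-4-methylcyclohex-2-en-1-yl]butanal | O=CC[C@@H](C)[C@H]1C=C[C@](C)(O)CC1 | intermediate
13 | methyl propiolate | COC(=O)C#C | starting material
14 | methyl 3-(methylzincio)prop-2-ynoate | COC(=O)C#C[Zn]C | intermediate
15 | methyl (4S,6R)-4-hydroxy-6-[(1S,4R)-4-hydroxy-4-methylcyclohex-2-en-1-yl]hept-2-ynoate | COC(=O)C#C[C@H](C[C@@H](C)[C@H]1C=C[C@](C)(O)CC1)O | intermediate
16 | sodium alkenylalanate: five-membered O–Al ring through O4, C4, C3 and C2 of 15, with two 2-methoxyethoxy groups on aluminium | [Na+].COCCO[Al-]1(OCCOC)O[C@@H](C[C@@H](C)[C@H]2C=C[C@](C)(O)CC2)C=C1C(=O)OC | intermediate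
17 | methyl (2Z,4S,6R)-4-hydroxy-6-[(1S,4R)-4-hydroxy-4-methylcyclohex-2-en-1-yl]-2-iodohept-2-enoate | COC(=O)/C(I)=C/[C@H](C[C@@H](C)[C@H]1C=C[C@](C)(O)CC1)O | intermediate
18 | 5-bromo-2-methylpent-2-ene | CC(C)=CCCBr | starting material
19 | (4-methylpent-3-en-1-yl)zinc bromide | CC(C)=CCC[Zn]Br | intermediate
20 | methyl (2E,4S,6R)-4-hydroxy-6-[(1S,4R)-4-hydroxy-4-methylcyclohex-2-en-1-yl]-2-(4-methylpent-3-en-1-yl)hept-2-enoate | COC(=O)/C(=C/[C@H](C[C@@H](C)[C@H]1C=C[C@](C)(O)CC1)O)CCC=C(C)C | intermediate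
21 | methyl (2E,4S,6R)-4-acetoxy-6-[(1S,4R)-4-hydroxy-4-methylcyclohex-2-en-1-yl]-2-(4-methylpent-3-en-1-yl)hept-2-enoate | COC(=O)/C(=C/[C@H](C[C@@H](C)[C@H]1C=C[C@](C)(O)CC1)OC(C)=O)CCC=C(C)C | target

Total step count: 10. Longest linear sequence: 10 steps (1 → 21).

Steps most likely to fail

Step 3. What may go wrong: enolisation toward the silyloxy-bearing carbon, polymerisation of the vinyl ketone, or closure to the fused Robinson ketol instead of the bridged one. Fallback: the two bonds are made in separate, regiochemically forced events. Setting out again from 1, nucleophilic epoxidation (H2O2, NaOH, MeOH, 0 °C) anti to the methyl group gives the epoxy ketone (1R,4R,6R)-4-methyl-7-oxabicyclo[4.1.0]heptan-2-one F1, which can enolise only at the required carbon. Its lithium enolate (LiN(i-Pr)2, THF, −78 °C) adds to 5 trans to the methyl group to give the epoxy diketone F2. SmI2 (THF, −78 °C) then cleaves the α-C–O bond of the epoxy ketone, and the resulting β-oxido samarium enolate closes the bridged aldol to the diol ketone F3. TBSCl/imidazole silylates the secondary alcohol only and the route is rejoined at 8.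

Step 4. What may go wrong: delivery of hydrogen to the other face of the bridge carbonyl, which would place the later leaving group antiperiplanar to bonds of the ring that must survive. Fallback: from 8, NaBH4 (MeOH, 0 °C) is allowed to give the epimeric (9R)-diol F4, and the carbinol is then equilibrated by Meerwein–Ponndorf–Verley/Oppenauer hydride exchange (Al(Oi-Pr)3, i-PrOH, a little acetone, toluene, 80 °C). The aluminium chelate of the cis-1,3-diaxial diol is the thermodynamic sink, and the route is rejoined at 9.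

Step 7. What may go wrong: poor facial selectivity, and aldol self-condensation of the unbranched aldehyde under the zinc alkoxide conditions. Fallback: from 12, addition of LiC≡CCO2Me (from 13 and LiN(SiMe3)2, THF, −78 °C) without stereocontrol gives 15 together with its (4R)-epimer F5. Dess–Martin periodinane (CH2Cl2, 0 °C) oxidises the mixture to the ynone F6, and (S)-Alpine-borane (THF, rt) reduces F6 under reagent control, rejoining the route at 15.

Further compounds
F1 | step 3 | (1R,4R,6R)-4-methyl-7-oxabicyclo[4.1.0]heptan-2-one | C[C@H]1CC(=O)[C@@H]2O[C@@H]2C1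
F2 | step 3 | (1R,3S,4R,6R)-4-methyl-3-(3-oxobutyl)-7-oxabicyclo[4.1.0]heptan-2-one | CC(=O)CC[C@H]1[C@H](C)C[C@H]2O[C@H]2C1=O
F3 | step 3 | (1S,2R,5S,6R,8R)-2,8-dihydroxy-2,6-dimethylbicyclo[3.3.1]nonan-9-one | O=C1[C@@H]2[C@](C)(O)CC[C@H]1[C@H](C)C[C@H]2O
F4 | step 4 | (1S,2R,5S,6R,8R,9R)-8-[(tert-butyldimethylsilyl)oxy]-2,6-dimethylbicyclo[3.3.1]nonane-2,9-diol | O[C@H]1[C@@H]2[C@](C)(O)CC[C@H]1[C@H](C)C[C@H]2O[Si](C)(C)C(C)(C)C
F5 | step 7 | methyl (4R,6R)-4-hydroxy-6-[(1S,4R)-4-hydroxy-4-methylcyclohex-2-en-1-yl]hept-2-ynoate | COC(=O)C#C[C@@H](C[C@@H](C)[C@H]1C=C[C@](C)(O)CC1)O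
F6 | step 7 | methyl (6R)-6-[(1S,4R)-4-hydroxy-4-methylcyclohex-2-en-1-yl]-4-oxohept-2-ynoate | COC(=O)C#CC(=O)C[C@@H](C)[C@H]1C=C[C@](C)(O)CC1
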